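At early times the target made is little more than rate times clock, so two flasks with the same substrate and different catalyst, read at the same clock, give the ratio of their rates directly. That ratio is what you need in order to decide the next run: is the larch charge, with twice the catalyst of the maple run, worth making as drawn?

| flask | substrate | catalyst | time |
|---|---|---|---|
| ash | 0.250 M | 0.00130 M |  |
| maple | 0.150 M | 0.00130 M |  |
| cedar | 0.250 M | 0.00190 M |  |
| oak | 0.750 M | 0.00130 M |  |
| larch | 0.120 M | 0.00260 M | 5.9 h |

- ash run (time / h: [target] / M): 0.34: 0.012; 1.0: 0.039; 1.9: 0.066; 3.1: 0.100; 4.4: 0.136; 5.9: 0.162
- maple run (time / h: [target] / M): 0.34: 0.007; 1.0: 0.026; 1.9: 0.045; 3.1: 0.064; 4.4: 0.088; 5.9: 0.103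
- cedar run (time / h: [target] / M): 0.34: 0.022; 1.0: 0.037; 1.9: 0.080; 3.1: 0.108; 4.4: 0.151; 5.9: 0.178
- oak run (time / h: [target] / M): 0.34: 0.037; 1.0: 0.087; 1.9: 0.166; 3.1: 0.255; 4.4: 0.341; 5.9: 0.423

(readings scatter by 0.003 M)

- Overall: substrate -> target, with catalyst as catalyst.
- Constant volume, constant temperature.
- Bound and free are read together.
- An order is taken over about fifteen percent of the charge, up and down.

* reaction order in [catalyst] at the outset, round the charge of the ash run, defined at two percent of the substrate turned into target
* reaction order in [substrate] at the outset, round the charge of the ash run, defined at two percent of the substrate turned into target (one fixed amount of target, the same in the runs compared)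
* the maple run starts with 0.100 M less of substrate than the ash run, and with no target. Compared where both hold the same amount of substrate, once fifteen percent of what the maple run was charged with has turned into target, is the maple run faster, slower or alike (within a tenth)?
* target in the larch run at 5.9 h, as a share of the substrate charged

Follow one substrate molecule to its fork: it turns into target either by itself or through the catalyst. Call the fraction of the outset rate taken by the catalyst route the catalyst share. If that route scales with [catalyst] and the other ignores it, the share is also the order in [catalyst].

Here is my own reckoning. Summed over the readings up to 3.1 h, when the ash run has turned 40.0% of its charge, the ash run gives 0.217 M and the cedar run 0.247 M. The ratio is 1.14 for 1.46 times the catalyst, which puts the catalyst share of the ash run at 0.300, give or take 0.0847 from the scatter.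

For the larch run, I start from the maple run, the nearest charge. Its pseudo-first-order constant, −ln(1 − turned share)/time, comes to 0.197 h⁻¹ at 5.9 h. The share of 0.300 was read at the charge of the ash run, so I don't lend it to the maple run. Instead I take the same constant in the ash run, 0.177 h⁻¹, and multiply it by one minus the share, which gives 0.124 h⁻¹ for the route without catalyst, a part I assume to be the same in both flasks. That leaves 0.0727 h⁻¹ of the maple constant to the catalyst, a share of 0.369 over the maple run, larger than the share in the ash run. The larch run has twice the catalyst of the maple run, so I scale that catalyst part up accordingly, holding it at its maple value per unit of catalyst although the larch charge is lower. This gives 0.269 h⁻¹, so the larch run should reach 79.6% at 5.9 h, against 68.7% in the maple run at that clock. That gain of 11 percentage points is enough for me to charge the larch run as drawn.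

The forecast differs from me on the catalyst. It says “Raising catalyst 1.46-fold raises the rate only about 1.17-fold”, and gives an order of 0.45 (0.3 to 0.62). For the larch run it gives 80% (74% to 86%), beside my 79.6%. Its substrate order is 0.8 (0.7 to 0.92), and it calls the maple run alike with the ash run; I add nothing to either.

The flask gives a catalyst order of 0.30, a substrate order of 0.81, alike for the maple comparison and 84.7% for the larch run, from these steps:

    catalyst + substrate → target + catalyst (122.8 L mol⁻¹ h⁻¹)
    substrate → target (0.1109 h⁻¹)
    catalyst + substrate ⇌ idle catalyst-substrate complex, settled at all times (9.690 L mol⁻¹)

The simulated early rates are 0.044 M h⁻¹ in the cedar run and 0.039 M h⁻¹ in the ash run. Now carry the catalyst share to the oak run. The uncatalysed part of the ash rate, 0.0273 M h⁻¹, scaled by the charge ratio of 3.00, is 0.0812 M h⁻¹. That leaves 0.0158 M h⁻¹ of the simulated oak rate of 0.097 M h⁻¹ for the catalyst, a share of 0.163 in the oak run, smaller than the 0.300 of the ash run.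

The earlier runs and the new flask come from a simulation for an exercise; noise was put on by code.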